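**Strategy.** The cyclohexene ring is opened across its trisubstituted C2=C3 double bond (the C(CH3)=CH unit next to the benzylic CH that carries the coumarin-8-yl group), which leads back to an acyclic 1,7-diene with a vinyl and an isopropenyl terminus. Ring-closing metathesis forms this double bond and the six-membered ring in one operation. Its precursor, a γ,δ-unsaturated aldehyde, is assembled in a single enantioselective iridium/amine dual-catalytic allylation of 5-methylhex-5-enal with a racemic coumarinyl vinyl carbinol, which sets the benzylic stereocentre. The quaternary centre follows by methylation of the ring aldehyde enolate anti to the aryl group, and the styryl arm by methylenation and Heck coupling.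

Key step: step 6

Assumption: the (S)-ligand on iridium is taken to deliver the required benzylic configuration, by analogy with dual iridium/amine allylations of 2,6-dioxygenated aryl vinyl carbinols; if the first run shows the opposite sense, the mirror-image ligand is used.

Step 1
Reactants: 1 7-hydroxy-2-oxo-2H-chromene-8-carbaldehyde
Product: 2 7-methoxy-2-oxo-2H-chromene-8-carbaldehyde
Conditions: MeI, K2CO3, acetone, reflux
Reagents that add atoms: iodomethane, CI
Why: Williamson ether synthesis; the phenol is the only acidic site and its potassium phenoxide is methylated on oxygen.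

Step 2
Reactants: 2 7-methoxy-2-oxo-2H-chromene-8-carbaldehyde
Product: 3 racemic 8-(1-hydroxyprop-2-en-1-yl)-7-methoxy-2H-chromen-2-one
Conditions: CH2=CHMgBr (1.1 equiv), THF, −78 °C; aq NH4Cl
Reagents that add atoms: vinylmagnesium bromide, C=C[Mg]Br
Why: Grignard 1,2-addition; at −78 °C the aldehyde is far more electrophilic than the coumarin lactone, and the racemic carbinol suffices because step 5 is enantioconvergent.

Step 3
Reactants: 4 ethyl 5-oxohexanoate
Product: 5 ethyl 5-methylhex-5-enoate
Conditions: Ph3PCH3Br, KOtBu, THF, 0 °C to 25 °C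
Reagents that add atoms: methyltriphenylphosphonium bromide, C[P+](c1ccccc1)(c1ccccc1)c1ccccc1.[Br-]
Why: Wittig methylenation; the unstabilised ylide attacks the ketone and leaves the ethyl ester untouched.

Step 4
Reactants: 5 ethyl 5-methylhex-5-enoate
Product: 6 5-methylhex-5-enal
Conditions: iBu2AlH (1.05 equiv), CH2Cl2, −78 °C; MeOH, then aq potassium sodium tartrate
Reagents that add atoms: none
Why: Partial ester reduction with diisobutylaluminium hydride; the tetrahedral aluminium hemiacetal is stable at −78 °C and releases the aldehyde only on work-up.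

Step 5
Reactants: 3 racemic 8-(1-hydroxyprop-2-en-1-yl)-7-methoxy-2H-chromen-2-one; 6 5-methylhex-5-enal (3 equiv)
Product: 7 (2R,3R)-3-(7-methoxy-2-oxo-2H-chromen-8-yl)-2-(3-methylbut-3-en-1-yl)pent-4-enal
Conditions: [Ir(cod)Cl]2 (3 mol%), (S)-BINOL-derived N-(dibenzo[b,f]azepin-5-yl) phosphoramidite–olefin ligand (12 mol%), (S)-2-{bis[3,5-bis(trifluoromethyl)phenyl](trimethylsilyloxy)methyl}pyrrolidine (15 mol%), ZnBr2 (8 mol%), ClCH2CH2Cl, 25 °C
Reagents that add atoms: none
Why: Enantioselective α-allylation of an aldehyde by merged iridium allylic substitution and enamine catalysis; both enantiomers of 3 ionise with loss of water to the same allyliridium complex, which the enamine of 6 attacks at the branched terminus, so that the ligand on iridium sets the benzylic centre and the amine sets the α-centre (the latter is erased again in step 7).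

Step 6
Reactants: 7 (2R,3R)-3-(7-methoxy-2-oxo-2H-chromen-8-yl)-2-(3-methylbut-3-en-1-yl)pent-4-enal
Product: 8 (1R,2R)-2-(7-methoxy-2-oxo-2H-chromen-8-yl)-4-methylcyclohex-3-ene-1-carbaldehyde
Conditions: second-generation Grubbs catalyst RuCl2(=CHPh)(H2IMes)(PCy3) (5 mol%), CH2Cl2 (0.01 M), 40 °C
Reagents that add atoms: none
Why: Ring-closing olefin metathesis: the ruthenium benzylidene initiates at the unhindered vinyl group on the benzylic carbon, the resulting alkylidene adds in a [2+2] sense to the 1,1-disubstituted isopropenyl end, and cycloreversion of the ruthenacyclobutane releases the cyclohexene with its trisubstituted C(CH3)=CH bond while ethene leaves the solution. The closest known reaction type is the ring-closing metathesis of 1,7-dienes that pair a vinyl with a 2-propenyl terminus to give 1-methylcyclohexenes, including substrates with a 2,6-dioxygenated aryl group on the allylic carbon and a free aldehyde. The six-membered carbocycle is closed by intramolecular alkylidene transfer within the 1,7-diene, and no smaller ring can compete because the only other alkenes are the coumarin C3=C4 bonds. No stereocentre is formed; both existing ones lie outside the reacting carbons, and the neutral conditions leave the epimerisable aldehyde α-carbon untouched. The step needs chemoselectivity for the two terminal alkenes over the lactone alkene of the coumarin and ring closure over dimerisation, which the inertness of the electron-poor endocyclic cis-disubstituted alkene towards ruthenium alkylidenes and high dilution secure.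

Step 7
Reactants: 8 (1R,2R)-2-(7-methoxy-2-oxo-2H-chromen-8-yl)-4-methylcyclohex-3-ene-1-carbaldehyde
Product: 10 (1S,2S)-2-(7-methoxy-2-oxo-2H-chromen-8-yl)-1,4-dimethylcyclohex-3-ene-1-carbaldehyde, via potassium enolate 9 (not isolated)
Conditions: KN(SiMe3)2, THF, −78 °C; MeI, −78 °C to −20 °C
Reagents that add atoms: iodomethane, CI
Why: α-Alkylation of an aldehyde enolate; the exocyclic enolate is methylated on carbon from the ring face anti to the neighbouring coumarinyl group (held pseudoaxial by allylic strain), so that the methyl group enters trans and the formyl group ends cis to the aryl group, which sets the quaternary centre.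

Step 8
Reactants: 10 (1S,2S)-2-(7-methoxy-2-oxo-2H-chromen-8-yl)-1,4-dimethylcyclohex-3-ene-1-carbaldehyde
Product: 11 8-[(1R,6R)-6-ethenyl-3,6-dimethylcyclohex-2-en-1-yl]-7-methoxy-2H-chromen-2-one
Conditions: Ph3PCH3Br, KN(SiMe3)2, THF, 0 °C; then 10, −78 °C to 0 °C
Reagents that add atoms: methyltriphenylphosphonium bromide, C[P+](c1ccccc1)(c1ccccc1)c1ccccc1.[Br-]
Why: Wittig methylenation; the non-enolisable neopentyl aldehyde reacts with the small unstabilised ylide faster than the coumarin lactone, and the quaternary centre cannot epimerise.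

Step 9
Reactants: 12 7-hydroxy-2H-chromen-2-one
Product: 13 7-hydroxy-8-iodo-2H-chromen-2-one
Conditions: iodine, KI, aq NH3, 25 °C
Reagents that add atoms: iodine, [I][I]
Why: Electrophilic aromatic iodination; the phenoxide directs the electrophile to C8, the position ortho to the phenol oxygen that lies between the two ring oxygens.

Step 10
Reactants: 13 7-hydroxy-8-iodo-2H-chromen-2-one
Product: 14 8-iodo-7-methoxy-2H-chromen-2-one
Conditions: MeI, K2CO3, acetone, reflux
Reagents that add atoms: iodomethane, CI
Why: Williamson ether synthesis; the potassium phenoxide is methylated on oxygen.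

Step 11
Reactants: 11 8-[(1R,6R)-6-ethenyl-3,6-dimethylcyclohex-2-en-1-yl]-7-methoxy-2H-chromen-2-one; 14 8-iodo-7-methoxy-2H-chromen-2-one
Product: 15 8-[(1R,6R)-6-[(E)-2-(7-methoxy-2-oxo-2H-chromen-8-yl)ethenyl]-3,6-dimethylcyclohex-2-en-1-yl]-7-methoxy-2H-chromen-2-one
Conditions: Pd(OAc)2 (10 mol%), Bu4NCl, NaHCO3, DMF, 85 °C
Reagents that add atoms: none
Why: Mizoroki–Heck reaction; the arylpalladium iodide adds to the only monosubstituted alkene with the aryl group at the terminal carbon, and because the adjacent carbon is quaternary the syn β-hydride elimination can only go toward the benzylic hydrogen, which gives the (E)-styryl bond.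

**Compound list**

1 | 7-hydroxy-2-oxo-2H-chromene-8-carbaldehyde | O=Cc1c(O)ccc2ccc(=O)oc12 | starting material
2 | 7-methoxy-2-oxo-2H-chromene-8-carbaldehyde | O=Cc1c(OC)ccc2ccc(=O)oc12 | intermediate
3 | racemic 8-(1-hydroxyprop-2-en-1-yl)-7-methoxy-2H-chromen-2-one | C=CC(O)c1c(OC)ccc2ccc(=O)oc12 | intermediate
4 | ethyl 5-oxohexanoate | CCOC(=O)CCCC(C)=O | starting material
5 | ethyl 5-methylhex-5-enoate | CCOC(=O)CCCC(C)=C | intermediate
6 | 5-methylhex-5-enal | O=CCCCC(C)=C | intermediate
7 | (2R,3R)-3-(7-methoxy-2-oxo-2H-chromen-8-yl)-2-(3-methylbut-3-en-1-yl)pent-4-enal | O=C[C@H](CCC(C)=C)[C@@H](C=C)c1c(OC)ccc2ccc(=O)oc12 | intermediate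
8 | (1R,2R)-2-(7-methoxy-2-oxo-2H-chromen-8-yl)-4-methylcyclohex-3-ene-1-carbaldehyde (formyl trans to aryl) | O=C[C@@H]1CCC(C)=C[C@H]1c1c(OC)ccc2ccc(=O)oc12 | intermediate
9 | potassium [(2R)-2-(7-methoxy-2-oxo-2H-chromen-8-yl)-4-methylcyclohex-3-en-1-ylidene]methanolate (enolate geometry not defined) | [K+].[O-]C=C1CCC(C)=C[C@H]1c1c(OC)ccc2ccc(=O)oc12 | intermediate (not isolated)
10 | (1S,2S)-2-(7-methoxy-2-oxo-2H-chromen-8-yl)-1,4-dimethylcyclohex-3-ene-1-carbaldehyde (formyl cis to aryl) | O=C[C@@]1(C)CCC(C)=C[C@H]1c1c(OC)ccc2ccc(=O)oc12 | intermediate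
11 | 8-[(1R,6R)-6-ethenyl-3,6-dimethylcyclohex-2-en-1-yl]-7-methoxy-2H-chromen-2-one | C=C[C@@]1(C)CCC(C)=C[C@H]1c1c(OC)ccc2ccc(=O)oc12 | intermediate
12 | 7-hydroxy-2H-chromen-2-one | Oc1ccc2ccc(=O)oc2c1 | starting material
13 | 7-hydroxy-8-iodo-2H-chromen-2-one | Oc1ccc2ccc(=O)oc2c1I | intermediate
14 | 8-iodo-7-methoxy-2H-chromen-2-one | COc1ccc2ccc(=O)oc2c1I | intermediate
15 | 8-[(1R,6R)-6-[(E)-2-(7-methoxy-2-oxo-2H-chromen-8-yl)ethenyl]-3,6-dimethylcyclohex-2-en-1-yl]-7-methoxy-2H-chromen-2-one | COc1ccc2ccc(=O)oc2c1/C=C/[C@@]1(C)CCC(C)=C[C@H]1c1c(OC)ccc2ccc(=O)oc12 | target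

**Step count.** Total: 11 steps. Longest linear sequence: 7 steps (steps 1, 2, 5, 6, 7, 8, 11).

**Steps most likely to fail**

Step 5. Ionisation of the ortho,ortho-disubstituted carbinol may be slow, attack may drift to the linear terminus, and the sense of induction on this aryl group is assumed, not known. The fallback sets the benzylic centre by chirality transfer in a sigmatropic rearrangement; it sets out from 2 and comes back at 8. Wittig reaction of 2 with 1-(triphenylphosphoranylidene)propan-2-one should give (E)-4-(7-methoxy-2-oxo-2H-chromen-8-yl)but-3-en-2-one F1. Corey–Bakshi–Shibata reduction with the (R)-methyl oxazaborolidine and catecholborane should give 8-[(1E,3S)-3-hydroxybut-1-en-1-yl]-7-methoxy-2H-chromen-2-one F2. Johnson–Claisen rearrangement with triethyl orthoacetate and catalytic propionic acid at 140 °C should pass the carbinol configuration through a chair transition state to give ethyl (3S,4E)-3-(7-methoxy-2-oxo-2H-chromen-8-yl)hex-4-enoate F3. Alkylation of its enolate (LiN(SiMe3)2, DMPU, THF) with 4-iodo-2-methylbut-1-ene should give ethyl (3R,4E)-3-(7-methoxy-2-oxo-2H-chromen-8-yl)-2-(3-methylbut-3-en-1-yl)hex-4-enoate F4 as a mixture of C2 epimers. Reduction with iBu2AlH at −78 °C should give (3R,4E)-3-(7-methoxy-2-oxo-2H-chromen-8-yl)-2-(3-methylbut-3-en-1-yl)hex-4-enal F5. Ring-closing metathesis under the conditions of step 6, with loss of propene, should then give 8 together with its cis epimer (1S,2R)-2-(7-methoxy-2-oxo-2H-chromen-8-yl)-4-methylcyclohex-3-ene-1-carbaldehyde F6; the two need not be separated because step 7 turns both into enolate 9.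

Step 7. The base or the enolate may attack the coumarin lactone, methylation may occur on oxygen, or the facial selectivity may be insufficient. The fallback builds the quaternary centre under catalyst control before the ring is closed; it sets out from 5 and 3 and comes back at 10. Methylation of 5 (LiN(iPr)2, MeI, THF, −78 °C) should give racemic ethyl 2,5-dimethylhex-5-enoate F7, and reduction with iBu2AlH at −78 °C racemic 2,5-dimethylhex-5-enal F8. Allylation of F8 with 3 under [Ir(cod)Cl]2, the ligand of step 5, a cinchona-derived primary amine (9-amino-9-deoxy-epi-alkaloid of the hand that gives the 2S centre) and Cl3CCO2H should give (2S,3S)-3-(7-methoxy-2-oxo-2H-chromen-8-yl)-2-methyl-2-(3-methylbut-3-en-1-yl)pent-4-enal F9. Ring-closing metathesis as in step 6 should then give 10.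

Step 11. Crowding at both partners (an aryl iodide with two ortho substituents, a vinyl group on a quaternary carbon) may slow oxidative addition and migratory insertion until reduction of the iodide takes over. The fallback moves the carbon–carbon bond formation to a cross-coupling of a preformed (E)-alkenyl boronate; it sets out from 10 and comes back at 15. Takai–Utimoto-type borylolefination of 10 with 2-(dichloromethyl)-4,4,5,5-tetramethyl-1,3,2-dioxaborolane, CrCl2 and LiI in THF should give 7-methoxy-8-[(1R,6R)-3,6-dimethyl-6-[(E)-2-(4,4,5,5-tetramethyl-1,3,2-dioxaborolan-2-yl)ethenyl]cyclohex-2-en-1-yl]-2H-chromen-2-one F10. Suzuki–Miyaura coupling of F10 with 14 (Pd(dppf)Cl2, K3PO4, dioxane/water, 80 °C) should then give 15 with the E geometry retained.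

**Further compounds**

F1 | step 5 | (E)-4-(7-methoxy-2-oxo-2H-chromen-8-yl)but-3-en-2-one | CC(=O)/C=C/c1c(OC)ccc2ccc(=O)oc12
F2 | step 5 | 8-[(1E,3S)-3-hydroxybut-1-en-1-yl]-7-methoxy-2H-chromen-2-one | C[C@H](O)/C=C/c1c(OC)ccc2ccc(=O)oc12
F3 | step 5 | ethyl (3S,4E)-3-(7-methoxy-2-oxo-2H-chromen-8-yl)hex-4-enoate | CCOC(=O)C[C@@H](/C=C/C)c1c(OC)ccc2ccc(=O)oc12
F4 | step 5 | ethyl (3R,4E)-3-(7-methoxy-2-oxo-2H-chromen-8-yl)-2-(3-methylbut-3-en-1-yl)hex-4-enoate (mixture of C2 epimers) | CCOC(=O)C(CCC(C)=C)[C@@H](/C=C/C)c1c(OC)ccc2ccc(=O)oc12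
F5 | step 5 | (3R,4E)-3-(7-methoxy-2-oxo-2H-chromen-8-yl)-2-(3-methylbut-3-en-1-yl)hex-4-enal (mixture of C2 epimers) | O=CC(CCC(C)=C)[C@@H](/C=C/C)c1c(OC)ccc2ccc(=O)oc12
F6 | step 5 | (1S,2R)-2-(7-methoxy-2-oxo-2H-chromen-8-yl)-4-methylcyclohex-3-ene-1-carbaldehyde (formyl cis to aryl) | O=C[C@H]1CCC(C)=C[C@H]1c1c(OC)ccc2ccc(=O)oc12
F7 | step 7 | racemic ethyl 2,5-dimethylhex-5-enoate | CCOC(=O)C(C)CCC(C)=C
F8 | step 7 | racemic 2,5-dimethylhex-5-enal | O=CC(C)CCC(C)=C
F9 | step 7 | (2S,3S)-3-(7-methoxy-2-oxo-2H-chromen-8-yl)-2-methyl-2-(3-methylbut-3-en-1-yl)pent-4-enal | O=C[C@@](C)(CCC(C)=C)[C@@H](C=C)c1c(OC)ccc2ccc(=O)oc12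
F10 | step 11 | 7-methoxy-8-[(1R,6R)-3,6-dimethyl-6-[(E)-2-(4,4,5,5-tetramethyl-1,3,2-dioxaborolan-2-yl)ethenyl]cyclohex-2-en-1-yl]-2H-chromen-2-one | CC1(C)OB(/C=C/[C@@]2(C)CCC(C)=C[C@H]2c2c(OC)ccc3ccc(=O)oc23)OC1(C)C
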